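The numbers in the tables are simulated with constants of no real substance; noise was put on by code.

If one-to-one pairing with substrate were the partner's one use, 30 mM of partner could not run short against 5 mM of substrate. Yet in the theta run substrate stays flat within scatter from 10.0 s on, at a mean reading of 2.65%; call this fraction left F.

| flask | substrate | partner | remark | time |
|---|---|---|---|---|
| theta | 5 mM | 30 mM | run made earlier |  |
| flask | 5.0 mM | 20.0 mM |  | 6.0 min |

- theta (time / s: substrate / %, target / %): 10.0: 3.5, 26.4; 20.0: 1.9, 12.2; 40.0: 2.9, 4.5; 80.0: 2.3, 1.8

(readings scatter by 0.5 percentage points)

- which holds at 6.0 min: what has brought the reaction to rest, or that it has not come to rest (forward and back rates have come level / it is still moving / all of the substrate has reacted / the partner has run out first)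
- share of the substrate used up at 6.0 min
- target at 6.0 min, in percent of the substrate charged
- isomer of the product B at 6.0 min, in percent of the substrate charged

- the reaction counts as stopped when no species that holds the substrate changes by six tenths of a point or more over the second half of the time

My own reckoning reads that plateau as a ledger of the partner, supposing that partner also disappears by itself, first order. One entry is pairing, which books the substrate charged, c_A, minus c_A F. The other is loss, which books −κ ln F, where κ is the loss rate constant of partner over its rate constant of capture by substrate; dividing the two rates removes time. The books close when partner reaches zero. In the theta run pairing takes 4.87 mM, so loss holds 25.1 mM and κ reads 6.92 mM, a reading that carries the scatter of the plateau: the partner wasted per unit of −ln F, its waste constant.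

The flask charges 20.0 mM, and its books, solved for F by repetition, close at F = 10.6%. That is 4.47 mM paired, 15.5 mM lost and a conversion of 89.4%, with partner as limiting reagent. The ledger does not divide the used substrate among products.

The forecast differs: forward and back rates have come level, conversion 95.8% (94.5% to 97%), target 1.3% (0.5% to 2.2%), isomer of the product B 94.5% (92.5% to 96%), on the ground that the “end state is therefore an equilibrium”.

The flask gives: the partner has run out first, conversion 89.9%, target 1.69%, isomer of the product B 47.4%.

    substrate + partner → target (k = 21.0 /M/s)
    substrate + partner → isomer of the product A (k = 7.50 /M/s)
    substrate + partner → second isomer (k = 10.0 /M/s)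
    partner → decomposed reagent (k = 0.260 /s)
    target ⇌ isomer of the product B (K = 28.0, k = 0.0830 /s)

At 6.00 min this flask holds partner at 0% beside substrate at 10.1%, and 15.5 mM of decomposed reagent, while κ at the simulated conversion books 15.9 mM of loss. The neighbour flask, charged with 5.0 mM of partner, holds at 6.00 min partner at 0% and substrate at 62.8%. At that F its books show 1.86 mM paired and 3.22 mM lost, and its decomposed reagent stands at 3.14 mM.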